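Remark on the chemistry: (2R,3R)-(+)-fustin is taken as a commercial, enantiopure natural flavanonol. The sense of induction of the phosphoric acid in step 8 is assigned by analogy; a model benzhydrol should confirm it, and the antipodal catalyst is used if the sense is opposite. Some CIP descriptors (C3' of the lower unit, C4 of the upper unit) differ between the protected intermediates and the target only because O-substituents change the priorities; the spatial arrangement does not change.

## Structural features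

The target is a biflavonoid of two C15 units: an upper fisetinidol unit (benzo ring A, pyran ring C, catechol ring B) and a lower (+)-mollisacacidin unit, a (2R,3S,4R)-flavan-3,4-diol (benzo ring D, pyran ring F, catechol ring E). The units are joined by one C(sp3)–C(sp2) bond from C4 of ring C to C6' of ring D, a 4α→6 linkage. Ring C carries three adjacent stereocentres, C2, C3 and C4, in the all-trans arrangement (2-aryl and 4-aryl cis, 3-OH trans to both, all equatorial); ring F carries C2', C3' and C4', again all-trans. C4 is a diarylmethine carbon placed ortho to the pyran oxygen O1 on ring A, so the O1–C8a–C4a–C4 unit of ring C is a masked ortho-quinone methide whose methide carbon bears ring D; this is the feature the key step exploits. The benzylic C4'–OH, para to the 7'-oxygen, ionises easily in acid, so the lower unit is itself a C4 electrophile and the free polyphenol tends to self-condense. The six phenols are sensitive to air in base. The real difficulty is to make the C4–C6' junction with the 4α configuration and at C6' rather than C8', while the lower 3,4-diol survives.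

## Logic of the disconnections

20 is traced to 19 by cutting six phenolic O–CH2Ph bonds. The phenols must be masked through organolithium, acid and borane chemistry, and benzyl is the only group that tolerates an ortho-aryllithium. The demand on the forward step is a neutral hydrogenolysis that spares the benzylic C4'–OH.

19 is traced to 18 by cutting the two O–Si bonds at C3' and C4'. The silyl ethers keep the lower diol from acting as a proton source for the organometallics and reduce the tendency of C4'–O to ionise. The forward step must use fluoride only, with no acid.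

18 is traced to 16 by cutting the C3–O and C2–H bonds of ring C. This removes two of the three upper stereocentres and leaves an enol ether with the single stereocentre C4. The forward step must add H and boron syn, with boron at C3, on the face opposite the C4 aryl group.

16 is traced to 9 and 13 by cutting the C3–C4 and O1–C2 bonds, through 14 and 15. Stated in one sentence, the route is an enantioselective acid-catalysed [4+2] annulation between the ortho-quinone methide 14, whose methide carbon already carries the whole lower flavan unit, and the ring B enamide 13. The cut is made here because it closes ring C on the lower unit without ever making a flavan C4 cation; the linkage position on ring D is fixed beforehand, and the skeleton falls into three fragments of similar size. The forward step must ionise the diaryl carbinol selectively in the presence of the C4' silyl ether and must set C4 by catalyst control.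

9 is traced to 5 and 6 by cutting the C4–C6' bond as an aryl-metal addition to an aldehyde, through 7 and 8. The carbinol configuration is irrelevant because it is erased in 14, and the regiochemistry is carried by the C–Br bond. The forward step needs a bromine–lithium exchange that tolerates benzyl and silyl ethers.

5 is traced to 4, 3, 2 and 1 by cutting in turn the C6'–Br bond, two O–Si bonds, the C4'–H bond (hydride addition to a ketone, which sets C4') and three O–benzyl bonds. C2' and C3' come from the chiral pool compound 1. The forward steps require bromination para to O1' and hydride delivery that gives the 3,4-trans diol.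

13 is traced to 11 and 10, through 12, by cutting the N–acetyl bond and the C=N bond. This is standard functional group chemistry on a commercial ketone.

## Other disconnections considered

Alternative 1: Cut the C4–C6' bond in the biomimetic sense, which is the first idea that comes to mind. In the forward direction, acid would ionise 3 to the benzylic cation A1, and ring D of a second molecule of 3 would capture it in a Friedel–Crafts reaction to give 19 directly in about four steps. The chosen plan is preferred on three structural grounds. Electrophile and nucleophile are the same compound, and the product 19 keeps both a nucleophilic ring D and an ionisable C4'–O bond, so oligomers are expected. Ring D offers C6' and C8', so regioisomers are expected. The C4 configuration rests on substrate control alone. The chosen plan fixes the linkage by a C–Br bond, never forms A1, and sets C4 with a catalyst.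

Alternative 2: Cut the C4–C6' bond at the ketone oxidation level. Aryllithium 7 would add to the C4 carbonyl of the silylated flavanonol A2 to give the tertiary carbinol A3, and ionic hydrogenation (Et3SiH, acid) would then remove the C4 oxygen. The mechanism argues against it. Hydride should enter the 4-aryl cation anti to the C3 silyloxy group, which places the aryl group cis to it and gives the 3,4-cis (4β) epimer, the wrong one. In addition, the basic aryllithium can enolise A2 and open ring C by β-elimination of the ring aryloxide, and the acid step threatens the C4'–O bond.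

Alternative 3: Keep the ortho-quinone methide 14 but use the (E)-styrylboronate A4 as the two-carbon partner, so that one [4+2] cycloaddition gives the 3-boryl flavan A5 with C2, C3 and C4 set together, followed by C–B oxidation. This needs endo/exo and facial control at the same time. The boronate has no hydrogen-bond donor to organise the phosphate catalyst, and the boryl group lowers the nucleophilicity of the alkene. The step count equals that of the chosen plan (oxidation in place of hydroboration), so the added risk buys no simplicity. The chosen plan puts only C4 under catalyst control, with an N–H handle, and relays C2 and C3 by a substrate-controlled hydroboration.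

Key step: step 8

## Route

Step 1
Reactants: 1 (+)-fustin, (2R,3R)-2-(3,4-dihydroxyphenyl)-3,7-dihydroxychroman-4-one
Product: 2 (2R,3R)-7-(benzyloxy)-2-[3,4-bis(benzyloxy)phenyl]-3-hydroxychroman-4-one
Conditions: BnBr (3.3 equiv), K2CO3, DMF, rt, argon
Reagents that add atoms: benzyl bromide, BrCc1ccccc1
Why: Williamson etherification; the three phenols are far more acidic than the C3 alcohol, so carbonate should alkylate only them, and mild, oxygen-free conditions avoid ring opening and epimerisation of the flavanonol.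

Step 2
Reactants: 2 (2R,3R)-7-(benzyloxy)-2-[3,4-bis(benzyloxy)phenyl]-3-hydroxychroman-4-one
Product: 3 (2R,3S,4R)-7-(benzyloxy)-2-[3,4-bis(benzyloxy)phenyl]chromane-3,4-diol (2,3-trans-3,4-trans)
Conditions: NaBH4, MeOH/THF, 0 °C
Reagents that add atoms: none
Why: Borohydride reduction of a 2,3-trans-dihydroflavonol; axial hydride delivery to C4' of the half-chair should give the equatorial 4'-OH trans to the 3'-OH, the established outcome for this substrate class.

Step 3
Reactants: 3 (2R,3S,4R)-7-(benzyloxy)-2-[3,4-bis(benzyloxy)phenyl]chromane-3,4-diol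
Product: 4 (2R,3R,4R)-7-(benzyloxy)-2-[3,4-bis(benzyloxy)phenyl]-3,4-bis(tert-butyldimethylsilyloxy)chromane
Conditions: TBSOTf, 2,6-lutidine, CH2Cl2, −78 to 0 °C
Reagents that add atoms: tert-butyldimethylsilyl trifluoromethanesulfonate, CC(C)(C)[Si](C)(C)OS(=O)(=O)C(F)(F)F
Why: Silylation of both secondary alcohols under buffered, non-ionising conditions; no stereocentre is touched.

Step 4
Reactants: 4 (2R,3R,4R)-7-(benzyloxy)-2-[3,4-bis(benzyloxy)phenyl]-3,4-bis(tert-butyldimethylsilyloxy)chromane
Product: 5 (2R,3R,4R)-7-(benzyloxy)-2-[3,4-bis(benzyloxy)phenyl]-6-bromo-3,4-bis(tert-butyldimethylsilyloxy)chromane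
Conditions: NBS (1.0 equiv), CH2Cl2, −40 to 0 °C, dark
Reagents that add atoms: N-bromosuccinimide, O=C1CCC(=O)N1Br
Why: Electrophilic aromatic bromination; ring D, with two meta-disposed oxygens, is much more nucleophilic than the catechol or benzyl rings, and attack should occur at C6' (para to O1', one ortho neighbour) rather than at C8', which is flanked by two oxygens.

Step 5
Reactants: 5 (2R,3R,4R)-7-(benzyloxy)-2-[3,4-bis(benzyloxy)phenyl]-6-bromo-3,4-bis(tert-butyldimethylsilyloxy)chromane; 6 4-(benzyloxy)-2-hydroxybenzaldehyde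
Product: 9 5-(benzyloxy)-2-[{(2R,3R,4R)-7-(benzyloxy)-2-[3,4-bis(benzyloxy)phenyl]-3,4-bis(tert-butyldimethylsilyloxy)chroman-6-yl}(hydroxy)methyl]phenol (both carbinol epimers), via aryllithium 7 (not isolated), via sodium 5-(benzyloxy)-2-formylphenolate 8 (not isolated)
Conditions: 6, NaH, THF, 0 °C; separately 5, n-BuLi, THF, −78 °C; combine, −78 to −20 °C; aq NH4Cl
Reagents that add atoms: none
Why: Bromine–lithium exchange followed by 1,2-addition of the aryllithium to the aldehyde, whose phenol is masked in the flask as its sodium salt; the new carbinol centre forms as a mixture, which does not matter because step 8 erases it.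

Step 6
Reactants: 10 1-[3,4-bis(benzyloxy)phenyl]ethan-1-one
Product: 11 (E)-1-[3,4-bis(benzyloxy)phenyl]ethan-1-one oxime
Conditions: NH2OH·HCl, NaOAc, EtOH/H2O, 70 °C
Reagents that add atoms: hydroxylamine hydrochloride, [NH3+]O.[Cl-]
Why: Oxime condensation of an aryl methyl ketone; the (E) isomer with OH anti to the aryl group should predominate.

Step 7
Reactants: 11 (E)-1-[3,4-bis(benzyloxy)phenyl]ethan-1-one oxime
Product: 13 N-{1-[3,4-bis(benzyloxy)phenyl]ethenyl}acetamide, via oxime acetate 12 (not isolated)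
Conditions: Fe powder, Ac2O, AcOH, toluene, 70 °C
Reagents that add atoms: acetic anhydride, CC(=O)OC(C)=O
Why: Reductive acylation of a ketoxime; O-acetylation, N–O cleavage by zerovalent iron, N-acetylation and tautomerisation should give the enamide, with the benzyl ethers inert.

Step 8
Reactants: 9 5-(benzyloxy)-2-[{(2R,3R,4R)-7-(benzyloxy)-2-[3,4-bis(benzyloxy)phenyl]-3,4-bis(tert-butyldimethylsilyloxy)chroman-6-yl}(hydroxy)methyl]phenol; 13 N-{1-[3,4-bis(benzyloxy)phenyl]ethenyl}acetamide
Product: 16 (4S)-7-(benzyloxy)-2-[3,4-bis(benzyloxy)phenyl]-4-{(2R,3R,4R)-7-(benzyloxy)-2-[3,4-bis(benzyloxy)phenyl]-3,4-bis(tert-butyldimethylsilyloxy)chroman-6-yl}-4H-chromene, via (E)-ortho-quinone methide 14 (not isolated), via 2-acetamidochroman 15 (not isolated)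
Conditions: (R)-3,3'-bis(2,4,6-triisopropylphenyl)-1,1'-binaphthyl-2,2'-diyl hydrogen phosphate (10 mol %), 4 Å molecular sieves, CH2Cl2, 0 °C to rt; then 40 °C; argon
Reagents that add atoms: none
Why: The phosphoric acid should ionise the ortho-hydroxybenzhydrol 9 (both carbinol epimers, so the step is stereoconvergent) to the (E)-ortho-quinone methide 14, which stays hydrogen-bonded to the catalyst through its carbonyl oxygen while the phosphoryl oxygen binds the N–H of enamide 13. The nucleophilic CH2 terminus of 13 adds to the methide carbon (C3–C4 bond), and the phenolic oxygen closes ring C on the N-acyliminium carbon (O1–C2 bond; formally an inverse-electron-demand oxa-[4+2] cycloaddition, in the stepwise view a conjugate addition followed by 6-exo-trig closure) to give aminal 15. Warming lets the acid expel acetamide from 15 through the 2-aryl oxocarbenium ion, and loss of H3 gives the conjugated enol ether 16. The closest known reaction type is the chiral phosphoric acid-catalysed [4+2] annulation of ortho-quinone methides, generated in the flask from ortho-hydroxybenzhydrols, with acetophenone-derived enamides to 2-amidochromans and 4H-chromenes. The only stereocentre that survives, C4, is set by the catalyst pocket, which exposes one face of the methide carbon; the lower-unit stereocentres lie four or more bonds away across a flat arene and should exert little bias, and the C2 aminal centre is erased. The step needs chemoselective ionisation of the doubly benzylic, phenol-assisted carbinol over the mono-benzylic C4' silyl ether, which the far greater stabilisation of 14 secures, and the regiochemistry is fixed by polarity. Hydrolysis of 15 by the released water is not harmful, since the resulting keto-phenol recloses and dehydrates to the same 16.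

Step 9
Reactants: 16 (4S)-7-(benzyloxy)-2-[3,4-bis(benzyloxy)phenyl]-4-{(2R,3R,4R)-7-(benzyloxy)-2-[3,4-bis(benzyloxy)phenyl]-3,4-bis(tert-butyldimethylsilyloxy)chroman-6-yl}-4H-chromene
Product: 18 (2R,3S,4S)-7-(benzyloxy)-2-[3,4-bis(benzyloxy)phenyl]-4-{(2R,3R,4R)-7-(benzyloxy)-2-[3,4-bis(benzyloxy)phenyl]-3,4-bis(tert-butyldimethylsilyloxy)chroman-6-yl}chroman-3-ol (2,3-trans-3,4-trans), via C3 alkylborane 17 (not isolated)
Conditions: BH3·SMe2, THF, 0 °C to rt; then NaOH, H2O2, H2O, 0 °C
Reagents that add atoms: hydrogen peroxide, OO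
Why: Hydroboration–oxidation of a 2-aryl-4H-chromene; boron should go to C3 (β-carbon of the enol ether and the non-benzylic carbon) and add syn with hydrogen on the face opposite the C4 aryl group, and oxidation with retention then places the 3-OH trans to both aryl groups and sets C2 and C3 from C4.

Step 10
Reactants: 18 (2R,3S,4S)-7-(benzyloxy)-2-[3,4-bis(benzyloxy)phenyl]-4-{(2R,3R,4R)-7-(benzyloxy)-2-[3,4-bis(benzyloxy)phenyl]-3,4-bis(tert-butyldimethylsilyloxy)chroman-6-yl}chroman-3-ol
Product: 19 (2R,3S,4R)-7-(benzyloxy)-2-[3,4-bis(benzyloxy)phenyl]-6-{(2R,3S,4S)-7-(benzyloxy)-2-[3,4-bis(benzyloxy)phenyl]-3-hydroxychroman-4-yl}chromane-3,4-diol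
Conditions: Bu4NF, THF, 0 °C to rt
Reagents that add atoms: none
Why: Fluoride cleavage of the two silyl ethers under non-acidic conditions, so the benzylic C4'–O bond should not ionise and no stereocentre is at risk.

Step 11
Reactants: 19 (2R,3S,4R)-7-(benzyloxy)-2-[3,4-bis(benzyloxy)phenyl]-6-{(2R,3S,4S)-7-(benzyloxy)-2-[3,4-bis(benzyloxy)phenyl]-3-hydroxychroman-4-yl}chromane-3,4-diol
Product: 20 (2R,3S,4R)-2-(3,4-dihydroxyphenyl)-6-[(2R,3S,4R)-2-(3,4-dihydroxyphenyl)-3,7-dihydroxychroman-4-yl]chromane-3,4,7-triol, fisetinidol-(4α→6)-mollisacacidin (CNP0280090.3)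
Conditions: H2 (1 atm), Pd(OH)2/C, THF/MeOH, rt; filtration and freeze-drying without acid
Reagents that add atoms: none
Why: Hydrogenolysis of six aryl benzyl ethers under neutral conditions, which should be faster than cleavage of the secondary benzylic C4'–OH or of the pyran C2–O bonds; no stereocentre is involved.

## Compound list

1 | (+)-fustin, (2R,3R)-2-(3,4-dihydroxyphenyl)-3,7-dihydroxychroman-4-one | Oc1ccc2c(c1)O[C@H](c1ccc(O)c(O)c1)[C@@H](O)C2=O | starting material
2 | (2R,3R)-7-(benzyloxy)-2-[3,4-bis(benzyloxy)phenyl]-3-hydroxychroman-4-one | c1ccccc1COc1ccc2c(c1)O[C@H](c1ccc(OCc3ccccc3)c(OCc3ccccc3)c1)[C@@H](O)C2=O | intermediate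
3 | (2R,3S,4R)-7-(benzyloxy)-2-[3,4-bis(benzyloxy)phenyl]chromane-3,4-diol | c1ccccc1COc1ccc2c(c1)O[C@H](c1ccc(OCc3ccccc3)c(OCc3ccccc3)c1)[C@@H](O)[C@@H]2O | intermediate
4 | (2R,3R,4R)-7-(benzyloxy)-2-[3,4-bis(benzyloxy)phenyl]-3,4-bis(tert-butyldimethylsilyloxy)chromane | c1ccccc1COc1ccc2c(c1)O[C@H](c1ccc(OCc3ccccc3)c(OCc3ccccc3)c1)[C@@H](O[Si](C)(C)C(C)(C)C)[C@@H]2O[Si](C)(C)C(C)(C)C | intermediate
5 | (2R,3R,4R)-7-(benzyloxy)-2-[3,4-bis(benzyloxy)phenyl]-6-bromo-3,4-bis(tert-butyldimethylsilyloxy)chromane | c1ccccc1COc1c(Br)cc2c(c1)O[C@H](c1ccc(OCc3ccccc3)c(OCc3ccccc3)c1)[C@@H](O[Si](C)(C)C(C)(C)C)[C@@H]2O[Si](C)(C)C(C)(C)C | intermediate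
6 | 4-(benzyloxy)-2-hydroxybenzaldehyde | O=Cc1ccc(OCc2ccccc2)cc1O | starting material
7 | aryllithium from 5, lithium at C6 of the chromane | c1ccccc1COc1c([Li])cc2c(c1)O[C@H](c1ccc(OCc3ccccc3)c(OCc3ccccc3)c1)[C@@H](O[Si](C)(C)C(C)(C)C)[C@@H]2O[Si](C)(C)C(C)(C)C | intermediate (not isolated)
8 | sodium 5-(benzyloxy)-2-formylphenolate | [Na+].[O-]c1cc(OCc2ccccc2)ccc1C=O | intermediate (not isolated)
9 | 5-(benzyloxy)-2-[{(2R,3R,4R)-7-(benzyloxy)-2-[3,4-bis(benzyloxy)phenyl]-3,4-bis(tert-butyldimethylsilyloxy)chroman-6-yl}(hydroxy)methyl]phenol, both carbinol epimers | c1ccccc1COc1c(C(O)c4ccc(OCc5ccccc5)cc4O)cc2c(c1)O[C@H](c1ccc(OCc3ccccc3)c(OCc3ccccc3)c1)[C@@H](O[Si](C)(C)C(C)(C)C)[C@@H]2O[Si](C)(C)C(C)(C)C | intermediate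
10 | 1-[3,4-bis(benzyloxy)phenyl]ethan-1-one | CC(=O)c1ccc(OCc2ccccc2)c(OCc2ccccc2)c1 | starting material
11 | (E)-1-[3,4-bis(benzyloxy)phenyl]ethan-1-one oxime | C/C(=N\O)c1ccc(OCc2ccccc2)c(OCc2ccccc2)c1 | intermediate
12 | (E)-1-[3,4-bis(benzyloxy)phenyl]ethan-1-one O-acetyloxime | C/C(=N\OC(C)=O)c1ccc(OCc2ccccc2)c(OCc2ccccc2)c1 | intermediate (not isolated)
13 | N-{1-[3,4-bis(benzyloxy)phenyl]ethenyl}acetamide | C=C(NC(C)=O)c1ccc(OCc2ccccc2)c(OCc2ccccc2)c1 | intermediate
14 | (E)-3-(benzyloxy)-6-[{(2R,3R,4R)-7-(benzyloxy)-2-[3,4-bis(benzyloxy)phenyl]-3,4-bis(tert-butyldimethylsilyloxy)chroman-6-yl}methylidene]cyclohexa-2,4-dien-1-one | O=C1C=C(OCc2ccccc2)C=C/C1=C\c1cc2c(cc1OCc1ccccc1)O[C@H](c1ccc(OCc3ccccc3)c(OCc3ccccc3)c1)[C@@H](O[Si](C)(C)C(C)(C)C)[C@@H]2O[Si](C)(C)C(C)(C)C | intermediate (not isolated)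
15 | N-[(4S)-7-(benzyloxy)-2-[3,4-bis(benzyloxy)phenyl]-4-{(2R,3R,4R)-7-(benzyloxy)-2-[3,4-bis(benzyloxy)phenyl]-3,4-bis(tert-butyldimethylsilyloxy)chroman-6-yl}chroman-2-yl]acetamide, C2 epimers | c1ccccc1COc1ccc2c(c1)OC(NC(C)=O)(c1ccc(OCc3ccccc3)c(OCc3ccccc3)c1)C[C@@H]2c1cc2c(cc1OCc1ccccc1)O[C@H](c1ccc(OCc3ccccc3)c(OCc3ccccc3)c1)[C@@H](O[Si](C)(C)C(C)(C)C)[C@@H]2O[Si](C)(C)C(C)(C)C | intermediate (not isolated)
16 | (4S)-7-(benzyloxy)-2-[3,4-bis(benzyloxy)phenyl]-4-{(2R,3R,4R)-7-(benzyloxy)-2-[3,4-bis(benzyloxy)phenyl]-3,4-bis(tert-butyldimethylsilyloxy)chroman-6-yl}-4H-chromene | c1ccccc1COc1ccc2c(c1)OC(c1ccc(OCc3ccccc3)c(OCc3ccccc3)c1)=C[C@@H]2c1cc2c(cc1OCc1ccccc1)O[C@H](c1ccc(OCc3ccccc3)c(OCc3ccccc3)c1)[C@@H](O[Si](C)(C)C(C)(C)C)[C@@H]2O[Si](C)(C)C(C)(C)C | intermediate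
17 | C3 alkylborane of 16 (BH2 at C3, trans to both aryl groups) | c1ccccc1COc1ccc2c(c1)O[C@H](c1ccc(OCc3ccccc3)c(OCc3ccccc3)c1)[C@@H](B)[C@@H]2c1cc2c(cc1OCc1ccccc1)O[C@H](c1ccc(OCc3ccccc3)c(OCc3ccccc3)c1)[C@@H](O[Si](C)(C)C(C)(C)C)[C@@H]2O[Si](C)(C)C(C)(C)C | intermediate (not isolated)
18 | (2R,3S,4S)-7-(benzyloxy)-2-[3,4-bis(benzyloxy)phenyl]-4-{(2R,3R,4R)-7-(benzyloxy)-2-[3,4-bis(benzyloxy)phenyl]-3,4-bis(tert-butyldimethylsilyloxy)chroman-6-yl}chroman-3-ol | c1ccccc1COc1ccc2c(c1)O[C@H](c1ccc(OCc3ccccc3)c(OCc3ccccc3)c1)[C@@H](O)[C@@H]2c1cc2c(cc1OCc1ccccc1)O[C@H](c1ccc(OCc3ccccc3)c(OCc3ccccc3)c1)[C@@H](O[Si](C)(C)C(C)(C)C)[C@@H]2O[Si](C)(C)C(C)(C)C | intermediate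
19 | (2R,3S,4R)-7-(benzyloxy)-2-[3,4-bis(benzyloxy)phenyl]-6-{(2R,3S,4S)-7-(benzyloxy)-2-[3,4-bis(benzyloxy)phenyl]-3-hydroxychroman-4-yl}chromane-3,4-diol | c1ccccc1COc1ccc2c(c1)O[C@H](c1ccc(OCc3ccccc3)c(OCc3ccccc3)c1)[C@@H](O)[C@@H]2c1cc2c(cc1OCc1ccccc1)O[C@H](c1ccc(OCc3ccccc3)c(OCc3ccccc3)c1)[C@@H](O)[C@@H]2O | intermediate
20 | (2R,3S,4R)-2-(3,4-dihydroxyphenyl)-6-[(2R,3S,4R)-2-(3,4-dihydroxyphenyl)-3,7-dihydroxychroman-4-yl]chromane-3,4,7-triol | Oc1ccc2c(c1)O[C@H](c1ccc(O)c(O)c1)[C@@H](O)[C@@H]2c1cc2c(cc1O)O[C@H](c1ccc(O)c(O)c1)[C@@H](O)[C@@H]2O | target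

## Step count and least certain steps

Total step count: 11. Longest linear sequence: 9 steps (steps 1, 2, 3, 4, 5, 8, 9, 10, 11); steps 6 and 7 form the short branch to 13.

Step 8 (key step). The most likely failure is poor facial selectivity at the methide carbon: the aryl group on it is an ortho-benzyloxy, ring-fused arene, bulkier than in the closest precedent, and may not fit the catalyst pocket. Other risks are slow, competing ionisation of the C4' silyl ether, hydrolysis of the enamide by the released water, and air oxidation of the 4H-chromene to a chromenylium ion; if the aminal persists, it would have to be isolated and eliminated separately with a trace of sulfonic acid. The fallback sets out from 5 (with 6 and 10) and returns at 16, and it sets C4 by a rhodium-catalysed conjugate arylation in the open chain. Compound 5 is lithiated (n-BuLi, −78 °C) and quenched with B(OMe)3 and water to give the lower-unit 6-boronic acid F1. Aldehyde 6 and ketone 10 are condensed (KOH, EtOH, Claisen–Schmidt) to the (E)-2-hydroxychalcone F2. Asymmetric 1,4-addition of F1 to F2 with [Rh(OH)(cod)]2 and the chiral diene (1S,4S)-2,5-diphenylbicyclo[2.2.2]octa-2,5-diene (K3PO4, dioxane/H2O, 50 °C) should give the β,β-diaryl ketone F3. Pyridinium p-toluenesulfonate in toluene then cyclodehydrates F3 to 16.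

Step 5. The aryllithium may add incompletely to the electron-rich, poorly soluble phenolate aldehyde and be lost by protonation; the benzhydrol may also lose water on acidic supports during purification. The fallback sets out from 5 and returns at 9 with the polarity reversed. Compound 5 is lithiated as before and formylated with DMF to the lower-unit 6-carbaldehyde F4. Bromomagnesium 3-(benzyloxy)phenolate (from 3-(benzyloxy)phenol and EtMgBr, toluene, rt) is then hydroxyalkylated by F4 ortho to the phenolate oxygen through a six-membered magnesium chelate, at the carbon para to the benzyloxy group, which gives 9.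

Step 9. Borane addition to the hindered, trisubstituted enol ether may be slow, which would allow β-elimination of the ring aryloxide from the β-aryloxy organoborane (ring opening) or erode the facial selectivity. The fallback sets out from 16 and returns at 18. Dihydroxylation with OsO4 and N-methylmorpholine N-oxide on the face opposite the C4 aryl group gives the 2,3-cis 2-hydroxy hemiketal diol F5. Ionic reduction (Et3SiH, BF3·OEt2, CH2Cl2/MeCN, −40 °C) through the C2 oxocarbenium ion, with axial hydride delivery as in the reduction of aryl C-glycoside lactols, should place ring B equatorial and give 18.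

Step 11. Hydrogenolytic loss of the benzylic C4'–OH may compete with debenzylation, and traces of acid during concentration may trigger ionisation and self-condensation of the free flavan-3,4-diol. The fallback sets out from 19 and returns at 20, carrying C4' through the deprotection as a ketone. MnO2 in CH2Cl2 oxidises only the benzylic C4' hydroxyl to the hexa-O-benzyl flavanonol ketone F6. Hydrogenolysis (H2, Pd(OH)2/C) gives the free hexaphenol ketone F7, which has no benzylic alcohol to lose. NaBH4 in EtOH at 0 °C, with axial hydride delivery as in step 2, gives 20.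

## Further compounds

F1 | step 8 | {(2R,3R,4R)-7-(benzyloxy)-2-[3,4-bis(benzyloxy)phenyl]-3,4-bis(tert-butyldimethylsilyloxy)chroman-6-yl}boronic acid | c1ccccc1COc1c(B(O)O)cc2c(c1)O[C@H](c1ccc(OCc3ccccc3)c(OCc3ccccc3)c1)[C@@H](O[Si](C)(C)C(C)(C)C)[C@@H]2O[Si](C)(C)C(C)(C)C
F2 | step 8 | (E)-3-[4-(benzyloxy)-2-hydroxyphenyl]-1-[3,4-bis(benzyloxy)phenyl]prop-2-en-1-one | O=C(/C=C/c1ccc(OCc2ccccc2)cc1O)c1ccc(OCc2ccccc2)c(OCc2ccccc2)c1
F3 | step 8 | (3S)-3-[4-(benzyloxy)-2-hydroxyphenyl]-1-[3,4-bis(benzyloxy)phenyl]-3-{(2R,3R,4R)-7-(benzyloxy)-2-[3,4-bis(benzyloxy)phenyl]-3,4-bis(tert-butyldimethylsilyloxy)chroman-6-yl}propan-1-one | O=C(C[C@@H](c1ccc(OCc3ccccc3)cc1O)c1cc2c(cc1OCc1ccccc1)O[C@H](c1ccc(OCc3ccccc3)c(OCc3ccccc3)c1)[C@@H](O[Si](C)(C)C(C)(C)C)[C@@H]2O[Si](C)(C)C(C)(C)C)c1ccc(OCc2ccccc2)c(OCc2ccccc2)c1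
F4 | step 5 | (2R,3R,4R)-7-(benzyloxy)-2-[3,4-bis(benzyloxy)phenyl]-3,4-bis(tert-butyldimethylsilyloxy)chromane-6-carbaldehyde | c1ccccc1COc1c(C=O)cc2c(c1)O[C@H](c1ccc(OCc3ccccc3)c(OCc3ccccc3)c1)[C@@H](O[Si](C)(C)C(C)(C)C)[C@@H]2O[Si](C)(C)C(C)(C)C
F5 | step 9 | 2,3-cis-2-hydroxy hemiketal diol of 16 (2-OH and 3-OH both trans to the C4 aryl group), 7-(benzyloxy)-2-[3,4-bis(benzyloxy)phenyl]-4-{lower-unit-6-yl}chromane-2,3-diol | c1ccccc1COc1ccc2c(c1)O[C@](O)(c1ccc(OCc3ccccc3)c(OCc3ccccc3)c1)[C@@H](O)[C@@H]2c1cc2c(cc1OCc1ccccc1)O[C@H](c1ccc(OCc3ccccc3)c(OCc3ccccc3)c1)[C@@H](O[Si](C)(C)C(C)(C)C)[C@@H]2O[Si](C)(C)C(C)(C)C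
F6 | step 11 | (2R,3R)-7-(benzyloxy)-2-[3,4-bis(benzyloxy)phenyl]-6-{(2R,3S,4S)-7-(benzyloxy)-2-[3,4-bis(benzyloxy)phenyl]-3-hydroxychroman-4-yl}-3-hydroxychroman-4-one | c1ccccc1COc1ccc2c(c1)O[C@H](c1ccc(OCc3ccccc3)c(OCc3ccccc3)c1)[C@@H](O)[C@@H]2c1cc2c(cc1OCc1ccccc1)O[C@H](c1ccc(OCc3ccccc3)c(OCc3ccccc3)c1)[C@@H](O)C2=O
F7 | step 11 | (2R,3R)-2-(3,4-dihydroxyphenyl)-6-[(2R,3S,4R)-2-(3,4-dihydroxyphenyl)-3,7-dihydroxychroman-4-yl]-3,7-dihydroxychroman-4-one, fisetinidol-(4α→6)-fustin | Oc1ccc2c(c1)O[C@H](c1ccc(O)c(O)c1)[C@@H](O)[C@@H]2c1cc2c(cc1O)O[C@H](c1ccc(O)c(O)c1)[C@@H](O)C2=O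
A1 | alternative 1 | (2R,3S)-7-(benzyloxy)-2-[3,4-bis(benzyloxy)phenyl]-3-hydroxychroman-4-ylium, benzylic C4 cation from 3 | c1ccccc1COc1ccc2c(c1)O[C@H](c1ccc(OCc3ccccc3)c(OCc3ccccc3)c1)[C@@H](O)[CH+]2
A2 | alternative 2 | (2R,3R)-7-(benzyloxy)-2-[3,4-bis(benzyloxy)phenyl]-3-(tert-butyldimethylsilyloxy)chroman-4-one | c1ccccc1COc1ccc2c(c1)O[C@H](c1ccc(OCc3ccccc3)c(OCc3ccccc3)c1)[C@@H](O[Si](C)(C)C(C)(C)C)C2=O
A3 | alternative 2 | tertiary carbinol from 7 and A2, 4-aryl-7-(benzyloxy)-2-[3,4-bis(benzyloxy)phenyl]-3-(tert-butyldimethylsilyloxy)chroman-4-ol with the lower unit as the 4-aryl group, C4 epimers | c1ccccc1COc1ccc2c(c1)O[C@H](c1ccc(OCc3ccccc3)c(OCc3ccccc3)c1)[C@@H](O[Si](C)(C)C(C)(C)C)C2(O)c1cc2c(cc1OCc1ccccc1)O[C@H](c1ccc(OCc3ccccc3)c(OCc3ccccc3)c1)[C@@H](O[Si](C)(C)C(C)(C)C)[C@@H]2O[Si](C)(C)C(C)(C)C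
A4 | alternative 3 | 2-{(E)-2-[3,4-bis(benzyloxy)phenyl]ethenyl}-4,4,5,5-tetramethyl-1,3,2-dioxaborolane | CC1(C)OB(/C=C/c2ccc(OCc3ccccc3)c(OCc3ccccc3)c2)OC1(C)C
A5 | alternative 3 | 2,3-trans-3,4-trans 3-(pinacolatoboryl)flavan cycloadduct of 14 and A4 | c1ccccc1COc1ccc2c(c1)O[C@H](c1ccc(OCc3ccccc3)c(OCc3ccccc3)c1)[C@@H](B3OC(C)(C)C(C)(C)O3)[C@@H]2c1cc2c(cc1OCc1ccccc1)O[C@H](c1ccc(OCc3ccccc3)c(OCc3ccccc3)c1)[C@@H](O[Si](C)(C)C(C)(C)C)[C@@H]2O[Si](C)(C)C(C)(C)C
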